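Rings A and B come from one intramolecular Diels–Alder reaction. Ring B is a cyclohexene whose C6=C7 bond lies between C5 and C8, with C9 and quaternary C10 opposite and ring A (C1–C4) bridging C10 and C5. Disconnecting C5–C10 and C8–C9 leads to an acyclic (2E,8E,10E)-trienoyl imide carrying (R)-4-benzyloxazolidin-2-one on the C11 carbonyl. One cycloaddition closes both rings and sets C5, C9 and C10; C8 is corrected later by equilibrating the C17 aldehyde. The C9 vinyl group is then joined to a (Z)-β-iodoenoate by B-alkyl Suzuki coupling.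

Key step: step 12

Remark on the chemistry: atoms carry labdane numbers (ring A = C1–C5, C10; ring B = C5–C10; side chain C11–C16; ring carboxyl C17; angular methyl C20), and the target is taken as (5R,8S,9R,10S,13E). In every bicyclic compound H5 is anti to the C20 methyl and the C9 substituent is syn to it; only C8 changes.

Step 1
Reactants: 1 5-chloro-1-(trimethylsilyl)pent-1-yne
Product: 2 5-iodo-1-(trimethylsilyl)pent-1-yne
Conditions: NaI (3 equiv), acetone, reflux
Reagents that add atoms: sodium iodide, [Na+].[I-]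
Why: Finkelstein exchange (SN2), driven by precipitation of NaCl, turns the sluggish primary chloride into an iodide fit for enolate alkylation.

Step 2
Reactants: 2 5-iodo-1-(trimethylsilyl)pent-1-yne; 3 methyl isobutyrate
Product: 5 methyl 2,2-dimethyl-7-(trimethylsilyl)hept-6-ynoate, via lithium ester enolate 4 (not isolated)
Conditions: 3, LiN(iPr)2 (1.1 equiv), THF, −78 °C; then 2, DMPU, −78 °C → rt
Reagents that add atoms: none
Why: The fully substituted lithium ester enolate is alkylated by the primary iodide (SN2 ester enolate alkylation), which creates the C4 quaternary carbon with both methyl groups while the silyl cap keeps the alkyne non-acidic.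

Step 3
Reactants: 5 methyl 2,2-dimethyl-7-(trimethylsilyl)hept-6-ynoate
Product: 6 2,2-dimethyl-7-(trimethylsilyl)hept-6-yn-1-ol
Conditions: LiAlH4, Et2O, 0 °C
Reagents that add atoms: none
Why: Hydride reduction of the hindered ester should give the neopentyl alcohol without touching the silyl alkyne.

Step 4
Reactants: 6 2,2-dimethyl-7-(trimethylsilyl)hept-6-yn-1-ol
Product: 7 2,2-dimethyl-7-(trimethylsilyl)hept-6-ynal
Conditions: Dess–Martin periodinane, CH2Cl2, rt
Reagents that add atoms: none
Why: Dess–Martin oxidation stops cleanly at the non-enolisable neopentyl aldehyde.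

Step 5
Reactants: 7 2,2-dimethyl-7-(trimethylsilyl)hept-6-ynal; 8 triethyl (E)-4-phosphonocrotonate
Product: 10 ethyl (2E,4E)-6,6-dimethyl-11-(trimethylsilyl)undeca-2,4-dien-10-ynoate, via lithiated phosphonate 9 (not isolated)
Conditions: 8, LiN(SiMe3)2, THF, −78 °C; then 7, −78 → 0 °C
Reagents that add atoms: none
Why: Vinylogous Horner–Wadsworth–Emmons olefination of the non-enolisable aldehyde should give the (2E,4E)-dienoate under thermodynamic control and brings C6, C7, C8 and C17.

Step 6
Reactants: 10 ethyl (2E,4E)-6,6-dimethyl-11-(trimethylsilyl)undeca-2,4-dien-10-ynoate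
Product: 11 (2E,4E)-6,6-dimethyl-11-(trimethylsilyl)undeca-2,4-dien-10-yn-1-ol
Conditions: iBu2AlH (2.5 equiv), CH2Cl2, −78 °C
Reagents that add atoms: none
Why: 1,2-Reduction of the dienoate by iBu2AlH gives the dienol and removes the electron-withdrawing group from the future diene.

Step 7
Reactants: 11 (2E,4E)-6,6-dimethyl-11-(trimethylsilyl)undeca-2,4-dien-10-yn-1-ol
Product: 12 tert-butyldiphenylsilyl ether of dienol 11
Conditions: TBDPSCl, imidazole, CH2Cl2, rt
Reagents that add atoms: tert-butyl(chloro)diphenylsilane, CC(C)(C)[Si](Cl)(c1ccccc1)c1ccccc1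
Why: Silylation of the primary allylic alcohol gives a bulky, weakly Lewis-basic ether that should survive AlMe3, Me2AlCl and mild base.

Step 8
Reactants: 12 tert-butyldiphenylsilyl ether of dienol 11
Product: 13 tert-butyl{[(2E,4E)-6,6-dimethylundeca-2,4-dien-10-yn-1-yl]oxy}diphenylsilane
Conditions: K2CO3 (cat.), MeOH, rt
Reagents that add atoms: none
Why: Methanolysis of the alkynyl C–Si bond (protodesilylation) frees the terminal alkyne while the hindered TBDPS ether is stable to K2CO3 in methanol.

Step 9
Reactants: 13 tert-butyl{[(2E,4E)-6,6-dimethylundeca-2,4-dien-10-yn-1-yl]oxy}diphenylsilane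
Product: 15 methyl (2E,8E,10E)-12-[(tert-butyldiphenylsilyl)oxy]-3,7,7-trimethyldodeca-2,8,10-trienoate, via alkenyldimethylalane 14 (not isolated)
Conditions: AlMe3 (2.5 equiv), Cp2ZrCl2 (0.25 equiv), CH2Cl2, 0 °C → rt; then ClCO2Me, 0 °C → rt
Reagents that add atoms: trimethylaluminium, C[Al](C)C; methyl chloroformate, COC(=O)Cl
Why: Zirconium-catalysed Negishi carboalumination adds Me–Al syn across the terminal alkyne with methyl on the internal carbon, and the alkenylalane is acylated with retention, so the C9=C10 bond is E and carries C20 and C11 while the internal diene is inert.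

Step 10
Reactants: 15 methyl (2E,8E,10E)-12-[(tert-butyldiphenylsilyl)oxy]-3,7,7-trimethyldodeca-2,8,10-trienoate
Product: 16 (2E,8E,10E)-12-[(tert-butyldiphenylsilyl)oxy]-3,7,7-trimethyldodeca-2,8,10-trienoic acid
Conditions: LiOH, THF/MeOH/H2O, 40 °C; then aq. HCl to pH 3
Reagents that add atoms: lithium hydroxide, [Li+].[OH-]
Why: Saponification of the methyl ester frees the acid, and the primary TBDPS ether and the enoate geometry should survive mild aqueous LiOH.

Step 11
Reactants: 16 (2E,8E,10E)-12-[(tert-butyldiphenylsilyl)oxy]-3,7,7-trimethyldodeca-2,8,10-trienoic acid; 17 (R)-4-benzyloxazolidin-2-one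
Product: 19 (R)-4-benzyl-3-[(2E,8E,10E)-12-(tert-butyldiphenylsilyloxy)-3,7,7-trimethyldodeca-2,8,10-trienoyl]oxazolidin-2-one, via mixed pivalic anhydride 18 (not isolated)
Conditions: PivCl, Et3N, THF, −20 °C; then 17, LiCl, −20 °C → rt
Reagents that add atoms: none
Why: The acid is activated as its mixed pivalic anhydride and N-acylates the oxazolidinone at the less hindered carbonyl under LiCl/Et3N, which avoids strong base and keeps the E enoyl geometry.

Step 12
Reactants: 19 (R)-4-benzyl-3-[(2E,8E,10E)-12-(tert-butyldiphenylsilyloxy)-3,7,7-trimethyldodeca-2,8,10-trienoyl]oxazolidin-2-one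
Product: 20 trans-octalin imide cycloadduct (C11 acyl oxazolidinone on C9; C17 CH2OTBDPS on C8 syn to C20)
Conditions: Me2AlCl (1.6 equiv), CH2Cl2, −30 → 0 °C
Reagents that add atoms: none
Why: Excess Me2AlCl converts the imide into a cationic bidentate aluminium chelate that locks the enoyl s-cis and lowers its LUMO, and the (E,E)-diene adds in a concerted, asynchronous [4+2] forming C5–C10 and C8–C9; the closest known reaction is the Me2AlCl-promoted type 1 intramolecular Diels–Alder reaction of N-(2,8,10-undecatrienoyl)oxazolidinones to trans-octalins, here stretched to a β-methyl dienophile. Ring A closes as a six-membered carbocycle through the four-carbon tether C1–C4 held in a chair, and ring B is the cyclohexene created by the cycloaddition itself. C9 and C10 are set with C11 and C20 cis by suprafacial addition to the E dienophile, C5 is set trans to C20 by the endo orientation of the chelated carbonyl, and C8 follows from the E,E diene with C17 syn to C11 (corrected in step 18). The absolute sense comes from the auxiliary, whose benzyl group shields the C9 si face of the chelated enoyl so that the diene adds to the C9 re face. The step needs endo (trans-fusion) and π-facial selectivity, which the rigid chelate, the chair tether and the folding effect of the C4 gem-dimethyl group should secure.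

Step 13
Reactants: 20 trans-octalin imide cycloadduct
Product: 21 C11 alcohol (C9 CH2OH; C17 CH2OTBDPS syn to C20)
Conditions: LiBH4, MeOH (1 equiv), THF, 0 °C
Reagents that add atoms: none
Why: Borohydride reduces the exocyclic imide carbonyl to the primary alcohol and releases the auxiliary (reductive cleavage of an N-acyloxazolidinone) without touching the alkene or the silyl ether.

Step 14
Reactants: 21 C11 alcohol
Product: 22 C11 aldehyde (C9 CHO; C17 CH2OTBDPS syn to C20)
Conditions: Dess–Martin periodinane, pyridine, CH2Cl2, 0 °C → rt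
Reagents that add atoms: none
Why: Buffered Dess–Martin oxidation should give the aldehyde without epimerising C9.

Step 15
Reactants: 22 C11 aldehyde
Product: 23 9-vinyl octalin silyl ether (C11=C12 vinyl on C9; C17 CH2OTBDPS syn to C20)
Conditions: Ph3PCH3Br, KN(SiMe3)2, THF, 0 °C; then 22, −78 → 0 °C
Reagents that add atoms: methyltriphenylphosphonium bromide, C[P+](c1ccccc1)(c1ccccc1)c1ccccc1.[Br-]
Why: Wittig methylenation with the preformed ylide at low temperature should convert the hindered aldehyde into the vinyl group (C12) faster than C9 can enolise.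

Step 16
Reactants: 23 9-vinyl octalin silyl ether
Product: 24 C17 alcohol (C8 CH2OH syn to C20)
Conditions: Bu4NF, THF, rt
Reagents that add atoms: none
Why: Fluoride cleaves the Si–O bond of the TBDPS ether and nothing else in the hydrocarbon skeleton reacts.

Step 17
Reactants: 24 C17 alcohol
Product: 25 8-epi C17 aldehyde (axial CHO syn to C20)
Conditions: Dess–Martin periodinane, pyridine, CH2Cl2, 0 °C
Reagents that add atoms: none
Why: Buffered Dess–Martin oxidation gives the β,γ-unsaturated aldehyde under neutral conditions, so C6=C7 should stay out of conjugation.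

Step 18
Reactants: 25 8-epi C17 aldehyde
Product: 26 C17 aldehyde (equatorial CHO anti to C20)
Conditions: K2CO3 (0.5 equiv), MeOH, 0 °C, monitored; pH 7 buffer quench
Reagents that add atoms: none
Why: Reversible α-deprotonation to the dienolate and kinetic α-reprotonation by methanol equilibrate C8, and relief of the syn-axial CHO/C20 interaction should drive the aldehyde to the equatorial epimer trans to the C9 vinyl group, provided the reaction is stopped before γ-protonation moves the alkene into conjugation.

Step 19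
Reactants: 26 C17 aldehyde
Product: 27 C17 carboxylic acid (equatorial CO2H on C8)
Conditions: NaClO2, NaH2PO4, 2-methylbut-2-ene, tBuOH/H2O, 0 °C → rt
Reagents that add atoms: sodium chlorite, [Na+].[O-]Cl=O
Why: Pinnick oxidation converts the aldehyde to the acid near pH 4 with an alkene scavenger, so neither C8 nor the two alkenes should be affected.

Step 20
Reactants: 27 C17 carboxylic acid
Product: 28 C17 tert-butyl ester (decalin fragment)
Conditions: tert-butyl 2,2,2-trichloroacetimidate (3 equiv), CH2Cl2/cyclohexane, rt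
Reagents that add atoms: tert-butyl 2,2,2-trichloroacetimidate, CC(C)(C)OC(=N)C(Cl)(Cl)Cl
Why: Acid-promoted tert-butyl transfer from the trichloroacetimidate esterifies the acid without base, so the C8 configuration is kept.

Step 21
Reactants: 29 prop-2-yn-1-ol
Product: 30 triisopropyl(prop-2-yn-1-yloxy)silane
Conditions: TIPSCl, imidazole, CH2Cl2, rt
Reagents that add atoms: chlorotriisopropylsilane, CC(C)[Si](Cl)(C(C)C)C(C)C
Why: Silylation of the primary alcohol installs a TIPS ether chosen to survive warm acetic acid in step 23.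

Step 22
Reactants: 30 triisopropyl(prop-2-yn-1-yloxy)silane
Product: 32 tert-butyl 4-(triisopropylsilyloxy)but-2-ynoate, via lithium acetylide 31 (not isolated)
Conditions: n-BuLi, THF, −78 °C; then Boc2O, −78 → 0 °C
Reagents that add atoms: di-tert-butyl dicarbonate, CC(C)(C)OC(=O)OC(=O)OC(C)(C)C
Why: Deprotonation of the terminal alkyne and C-acylation of the acetylide with Boc2O gives the tert-butyl ynoate and brings C15.

Step 23
Reactants: 32 tert-butyl 4-(triisopropylsilyloxy)but-2-ynoate
Product: 33 tert-butyl (Z)-3-iodo-4-(triisopropylsilyloxy)but-2-enoate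
Conditions: NaI (2 equiv), AcOH, 70 °C
Reagents that add atoms: sodium iodide, [Na+].[I-]
Why: Conjugate addition of iodide to the ynoate and protonation anti to iodine (anti hydroiodination) should give the (Z)-β-iodoenoate with iodine cis to the ester.

Step 24
Reactants: 28 C17 tert-butyl ester; 33 tert-butyl (Z)-3-iodo-4-(triisopropylsilyloxy)but-2-enoate
Product: 35 protected labdadiene diester (C16 OTIPS; C15 and C17 tert-butyl esters), via B-alkyl-9-BBN borane 34 (not isolated)
Conditions: 28, 9-BBN (1.5 equiv), THF, 0 °C → rt; then H2O, 33, PdCl2(dppf) (5 mol%), AsPh3, Cs2CO3, DMF, rt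
Reagents that add atoms: none
Why: 9-BBN hydroborates only the monosubstituted vinyl group, placing boron on C12, and the B-alkyl Suzuki–Miyaura coupling forms C12–C13 with retention of the iodoalkene geometry, so C12 ends cis to the C15 ester (13E).

Step 25
Reactants: 35 protected labdadiene diester
Product: 36 C16 alcohol (C15 and C17 tert-butyl esters)
Conditions: Bu4NF, AcOH, THF, 0 °C → rt
Reagents that add atoms: none
Why: Buffered fluoride removes the TIPS group, and the freed hydroxyl is trans to the C15 ester and cannot lactonise.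

Step 26
Reactants: 36 C16 alcohol
Product: 37 C16 acetate (C15 and C17 tert-butyl esters)
Conditions: Ac2O, pyridine, DMAP (cat.), CH2Cl2, 0 °C
Reagents that add atoms: acetic anhydride, CC(=O)OC(C)=O
Why: DMAP-catalysed acylation of the primary allylic alcohol installs the C16 acetate.

Step 27
Reactants: 37 C16 acetate
Product: 38 target CNP0108723.1
Conditions: CF3CO2H/CH2Cl2 (1:4), 0 °C → rt
Reagents that add atoms: none
Why: Acidolysis with loss of isobutene cleaves both tert-butyl esters, while the primary allylic acetate, the C8 stereocentre and both alkenes should be stable to CF3CO2H at room temperature.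

Compound list
1 | 5-chloro-1-(trimethylsilyl)pent-1-yne | ClCCCC#C[Si](C)(C)C | starting material
2 | 5-iodo-1-(trimethylsilyl)pent-1-yne | ICCCC#C[Si](C)(C)C | intermediate
3 | methyl isobutyrate | COC(=O)C(C)C | starting material
4 | lithium enolate of methyl isobutyrate | COC(O[Li])=C(C)C | intermediate
5 | methyl 2,2-dimethyl-7-(trimethylsilyl)hept-6-ynoate | COC(=O)C(C)(C)CCCC#C[Si](C)(C)C | intermediate
6 | 2,2-dimethyl-7-(trimethylsilyl)hept-6-yn-1-ol | OCC(C)(C)CCCC#C[Si](C)(C)C | intermediate
7 | 2,2-dimethyl-7-(trimethylsilyl)hept-6-ynal | O=CC(C)(C)CCCC#C[Si](C)(C)C | intermediate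
8 | triethyl (E)-4-phosphonocrotonate | CCOC(=O)/C=C/CP(=O)(OCC)OCC | starting material
9 | lithiated triethyl 4-phosphonocrotonate | CCOC(=O)/C=C/[CH-]P(=O)(OCC)OCC.[Li+] | intermediate
10 | ethyl (2E,4E)-6,6-dimethyl-11-(trimethylsilyl)undeca-2,4-dien-10-ynoate | CCOC(=O)/C=C/C=C/C(C)(C)CCCC#C[Si](C)(C)C | intermediate
11 | (2E,4E)-6,6-dimethyl-11-(trimethylsilyl)undeca-2,4-dien-10-yn-1-ol | OC/C=C/C=C/C(C)(C)CCCC#C[Si](C)(C)C | intermediate
12 | tert-butyl{[(2E,4E)-6,6-dimethyl-11-(trimethylsilyl)undeca-2,4-dien-10-yn-1-yl]oxy}diphenylsilane | CC(C)(C)[Si](OC/C=C/C=C/C(C)(C)CCCC#C[Si](C)(C)C)(c1ccccc1)c1ccccc1 | intermediate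
13 | tert-butyl{[(2E,4E)-6,6-dimethylundeca-2,4-dien-10-yn-1-yl]oxy}diphenylsilane | CC(C)(C)[Si](OC/C=C/C=C/C(C)(C)CCCC#C)(c1ccccc1)c1ccccc1 | intermediate
14 | (E)-alkenyldimethylalane from methylalumination of 13 (Al and the new methyl cis) | C[Al](C)/C=C(\C)CCCC(C)(C)/C=C/C=C/CO[Si](c1ccccc1)(c1ccccc1)C(C)(C)C | intermediate
15 | methyl (2E,8E,10E)-12-[(tert-butyldiphenylsilyl)oxy]-3,7,7-trimethyldodeca-2,8,10-trienoate | COC(=O)/C=C(\C)CCCC(C)(C)/C=C/C=C/CO[Si](c1ccccc1)(c1ccccc1)C(C)(C)C | intermediate
16 | (2E,8E,10E)-12-[(tert-butyldiphenylsilyl)oxy]-3,7,7-trimethyldodeca-2,8,10-trienoic acid | OC(=O)/C=C(\C)CCCC(C)(C)/C=C/C=C/CO[Si](c1ccccc1)(c1ccccc1)C(C)(C)C | intermediate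
17 | (R)-4-benzyloxazolidin-2-one | O=C1N[C@H](Cc2ccccc2)CO1 | starting material
18 | mixed pivalic anhydride of acid 16 | CC(C)(C)C(=O)OC(=O)/C=C(\C)CCCC(C)(C)/C=C/C=C/CO[Si](c1ccccc1)(c1ccccc1)C(C)(C)C | intermediate
19 | (R)-4-benzyl-3-[(2E,8E,10E)-12-(tert-butyldiphenylsilyloxy)-3,7,7-trimethyldodeca-2,8,10-trienoyl]oxazolidin-2-one | O=C1OC[C@@H](Cc2ccccc2)N1C(=O)/C=C(\C)CCCC(C)(C)/C=C/C=C/CO[Si](c1ccccc1)(c1ccccc1)C(C)(C)C | intermediate
20 | trans-octalin imide cycloadduct: C11 acyl (R)-4-benzyloxazolidinone on C9, CH2OTBDPS (C17) on C8, C6=C7 alkene; H5 anti to C20, C11 and C17 both syn to C20 | O=C1OC[C@@H](Cc2ccccc2)N1C(=O)[C@@H]1[C@H](CO[Si](c2ccccc2)(c2ccccc2)C(C)(C)C)C=C[C@@H]2C(C)(C)CCC[C@@]12C | intermediate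
21 | C11 alcohol: CH2OH on C9, CH2OTBDPS on C8 (both syn to C20), trans-fused 6-ene | OC[C@@H]1[C@H](CO[Si](c2ccccc2)(c2ccccc2)C(C)(C)C)C=C[C@@H]2C(C)(C)CCC[C@@]12C | intermediate
22 | C11 aldehyde: CHO on C9, CH2OTBDPS on C8 (both syn to C20) | O=C[C@@H]1[C@H](CO[Si](c2ccccc2)(c2ccccc2)C(C)(C)C)C=C[C@@H]2C(C)(C)CCC[C@@]12C | intermediate
23 | 9-vinyl octalin silyl ether: vinyl on C9, CH2OTBDPS on C8 (both syn to C20) | C=C[C@@H]1[C@H](CO[Si](c2ccccc2)(c2ccccc2)C(C)(C)C)C=C[C@@H]2C(C)(C)CCC[C@@]12C | intermediate
24 | C17 alcohol: CH2OH on C8 syn to C20 and to the C9 vinyl group | C=C[C@@H]1[C@H](CO)C=C[C@@H]2C(C)(C)CCC[C@@]12C | intermediate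
25 | 8-epi C17 aldehyde: axial CHO on C8, syn to C20 and cis to the C9 vinyl group | C=C[C@@H]1[C@H](C=O)C=C[C@@H]2C(C)(C)CCC[C@@]12C | intermediate
26 | C17 aldehyde: equatorial CHO on C8, anti to C20 and trans to the C9 vinyl group | C=C[C@@H]1[C@@H](C=O)C=C[C@@H]2C(C)(C)CCC[C@@]12C | intermediate
27 | C17 carboxylic acid: equatorial CO2H on C8, trans to the C9 vinyl group | C=C[C@@H]1[C@@H](C(=O)O)C=C[C@@H]2C(C)(C)CCC[C@@]12C | intermediate
28 | C17 tert-butyl ester (decalin fragment) | C=C[C@@H]1[C@@H](C(=O)OC(C)(C)C)C=C[C@@H]2C(C)(C)CCC[C@@]12C | intermediate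
29 | prop-2-yn-1-ol | C#CCO | starting material
30 | triisopropyl(prop-2-yn-1-yloxy)silane | C#CCO[Si](C(C)C)(C(C)C)C(C)C | intermediate
31 | lithium acetylide of 30 | [Li]C#CCO[Si](C(C)C)(C(C)C)C(C)C | intermediate
32 | tert-butyl 4-(triisopropylsilyloxy)but-2-ynoate | CC(C)[Si](C(C)C)(C(C)C)OCC#CC(=O)OC(C)(C)C | intermediate
33 | tert-butyl (Z)-3-iodo-4-(triisopropylsilyloxy)but-2-enoate | CC(C)[Si](C(C)C)(C(C)C)OC/C(I)=C/C(=O)OC(C)(C)C | intermediate
34 | B-alkyl-9-BBN borane from 28 (boron on C12) | B1(C2CCCC1CCC2)CC[C@@H]1[C@@H](C(=O)OC(C)(C)C)C=C[C@@H]2C(C)(C)CCC[C@@]12C | intermediate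
35 | protected labdadiene diester: (13E), C16 OTIPS, C15 and C17 tert-butyl esters | CC(C)[Si](C(C)C)(C(C)C)OC/C(=C/C(=O)OC(C)(C)C)CC[C@@H]1[C@@H](C(=O)OC(C)(C)C)C=C[C@@H]2C(C)(C)CCC[C@@]12C | intermediate
36 | C16 alcohol, C15 and C17 tert-butyl esters | OC/C(=C/C(=O)OC(C)(C)C)CC[C@@H]1[C@@H](C(=O)OC(C)(C)C)C=C[C@@H]2C(C)(C)CCC[C@@]12C | intermediate
37 | C16 acetate, C15 and C17 tert-butyl esters | CC(=O)OC/C(=C/C(=O)OC(C)(C)C)CC[C@@H]1[C@@H](C(=O)OC(C)(C)C)C=C[C@@H]2C(C)(C)CCC[C@@]12C | intermediate
38 | (5R,8S,9R,10S,13E)-16-acetoxylabda-6,13-diene-15,17-dioic acid (CNP0108723.1) | CC(=O)OC/C(=C/C(=O)O)CC[C@@H]1[C@@H](C(=O)O)C=C[C@@H]2C(C)(C)CCC[C@@]12C | target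

Total step count: 27. Longest linear sequence: 24 steps (steps 1–20, then 24–27); steps 21–23 make the side-chain fragment.

Steps most likely to fail

Step 12. The cycloaddition may stall, because the dienophile carries a β-methyl group and the C5–C10 bond joins a fully substituted carbon to a neopentyl-type carbon. The warming then needed could erode endo and facial control or let the Lewis acid ionise the dienylic silyl ether. The fallback replaces auxiliary control by catalyst control and sets out from acid 16. Acylation of oxazolidin-2-one (PivCl, Et3N, LiCl, THF) would give the achiral 3-[(2E,8E,10E)-trienoyl]oxazolidin-2-one F1. Cyclisation with [Cu((S,S)-tBu-box)](SbF6)2 (10 mol%, CH2Cl2, rt; tBu-box = 2,2'-isopropylidenebis(4-tert-butyl-2-oxazoline)), a dicationic complex of divalent copper and a known type of catalyst for enantioselective intramolecular Diels–Alder reactions of trienimides, should give the oxazolidinone cycloadduct F2. The square-planar chelate model predicts that the (S,S) ligand leaves the C9 re face open, so F2 should have the ring configuration of 20. Reduction of F2 with LiBH4/MeOH rejoins the route at alcohol 21.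

Step 18. Equilibration at C8 may be overtaken by migration of C6=C7 into conjugation with the aldehyde (γ-protonation of the dienolate), or may stop short of the equatorial epimer. The fallback corrects C8 at the ester oxidation level, where α-exchange in alkoxide/alcohol is expected to outpace double-bond migration and conjugation gains less. It sets out from aldehyde 25. Pinnick oxidation (NaClO2, NaH2PO4, 2-methylbut-2-ene) would give the 8-epi C17 acid F3. Esterification with tert-butyl 2,2,2-trichloroacetimidate would give the 8-epi C17 tert-butyl ester F4. Equilibration of F4 with KOtBu (0.2 equiv) in tBuOH/THF at rt should move the ester to the equatorial position, which is compound 28, where the route is rejoined.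

Step 13. Hydride may attack the ring carbonyl of the auxiliary instead of the exocyclic carbonyl, which is flanked by quaternary C10 and the substituted C8, giving ring-opened amide instead of the alcohol. The fallback sets out from imide 20. Hydrolysis with LiOH/H2O2 (THF/H2O, 0 °C), in which hydroperoxide selectively cleaves the exocyclic acyl group even of hindered imides, would give the C11 carboxylic acid F5 and the recovered auxiliary. Reduction of F5 with LiAlH4 (THF, 0 °C) rejoins the route at alcohol 21.

Further compounds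
F1 | step 12 | 3-[(2E,8E,10E)-12-(tert-butyldiphenylsilyloxy)-3,7,7-trimethyldodeca-2,8,10-trienoyl]oxazolidin-2-one | O=C1OCCN1C(=O)/C=C(\C)CCCC(C)(C)/C=C/C=C/CO[Si](c1ccccc1)(c1ccccc1)C(C)(C)C
F2 | step 12 | trans-octalin cycloadduct bearing the achiral oxazolidin-2-one on the C11 carbonyl (ring configuration as in 20) | O=C1OCCN1C(=O)[C@@H]1[C@H](CO[Si](c2ccccc2)(c2ccccc2)C(C)(C)C)C=C[C@@H]2C(C)(C)CCC[C@@]12C
F3 | step 18 | 8-epi C17 carboxylic acid (axial CO2H syn to C20, 9-vinyl) | C=C[C@@H]1[C@H](C(=O)O)C=C[C@@H]2C(C)(C)CCC[C@@]12C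
F4 | step 18 | 8-epi C17 tert-butyl ester (axial ester syn to C20, 9-vinyl) | C=C[C@@H]1[C@H](C(=O)OC(C)(C)C)C=C[C@@H]2C(C)(C)CCC[C@@]12C
F5 | step 13 | C11 carboxylic acid (CO2H on C9, CH2OTBDPS on C8, both syn to C20) | OC(=O)[C@@H]1[C@H](CO[Si](c2ccccc2)(c2ccccc2)C(C)(C)C)C=C[C@@H]2C(C)(C)CCC[C@@]12C
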